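**Retrosynthetic overview**

1. Numbering: C1 = prenyl bridgehead, C3 = aroyl carbon between C2 and C4, C5 = geranyl bridgehead, C6 = CH2, C7 = CH(prenyl), C8 = CMe2, C9 = bridging C=O; ring A = C1–C2–C3–C4–C5–C9, ring B = C1–C8–C7–C6–C5–C9.
2. Enabling feature: ring A alternates O-bearing carbons (C2, C4, C9) with C-bearing carbons (C1, C3, C5), so it is a dearomatized phloroglucinol. Without the C1 prenyl and C3 aroyl groups it is the mirror-symmetric 4,4-dialkyl-3,5-dimethoxycyclohexa-2,5-dienone 16, whose two enol ether carbons become diastereotopic once the chain on C5 carries C7.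
3. Key disconnection C1–C8: ring B closes last, by attack of an enol ether carbon on the tertiary C8 cation of an (R)-lavandulyl chain; this desymmetrizes ring A and sets C5 and C1 from C7. Afterwards only C1–prenyl (bridgehead lithiation) and C3–aroyl (vinyl lithiation) remain.
4. Dienone 16 comes from the flat arene 2-bromo-1,3-dimethoxybenzene: Negishi coupling with the (S)-lavandulyl zinc reagent, Birch reduction (dearomatization), C-geranylation of the dienyl anion, bis-allylic oxidation. C7 comes from an Evans-type dienolate alkylation.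
5. Ring order: benzene ring (bought) → ring A by dearomatization (steps 6–8) → ring B (step 9).

Key step: step 9

Remark on the chemistry: the enolized triketone of 28 is a set of rapidly equilibrating tautomers; names and descriptors refer to the drawn C4-enol form.

**Route**

Step 1
Reactants: 1 (4S)-4-benzyl-1,3-oxazolidin-2-one; 2 3-methylbut-2-enoyl chloride
Product: 3 (4S)-4-benzyl-3-(3-methylbut-2-enoyl)-1,3-oxazolidin-2-one
Conditions: n-BuLi, THF, −78 °C; then 2, −78 → 0 °C
Reagents that add atoms: none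
Why: N-acylation of the lithiated oxazolidinone by an acid chloride, the standard entry to Evans-type imides; no stereocentre is formed.

Step 2
Reactants: 3 (4S)-4-benzyl-3-(3-methylbut-2-enoyl)-1,3-oxazolidin-2-one; 4 1-bromo-3-methylbut-2-ene (prenyl bromide)
Product: 6 (4S)-4-benzyl-3-[(2S)-5-methyl-2-(prop-1-en-2-yl)hex-4-enoyl]-1,3-oxazolidin-2-one, via sodium dienolate 5 (not isolated)
Conditions: NaN(SiMe3)2, THF, −78 °C; then 4, −78 → −30 °C; cold quench
Reagents that add atoms: none
Why: γ-deprotonation should give the chelated (Z)-dienolate, which alkylates at the α-carbon on the face away from the benzyl group (Evans-type asymmetric alkylation in its deconjugative form), setting the future C7 as (S) at this stage.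

Step 3
Reactants: 6 (4S)-4-benzyl-3-[(2S)-5-methyl-2-(prop-1-en-2-yl)hex-4-enoyl]-1,3-oxazolidin-2-one
Product: 7 (2S)-5-methyl-2-(prop-1-en-2-yl)hex-4-en-1-ol ((S)-lavandulol)
Conditions: LiBH4, MeOH (1 equiv), Et2O, 0 °C
Reagents that add atoms: none
Why: reductive removal of the oxazolidinone auxiliary with LiBH4 passes through no enolizable intermediate, so the stereocentre and the skipped diene should survive.

Step 4
Reactants: 7 (2S)-5-methyl-2-(prop-1-en-2-yl)hex-4-en-1-ol
Product: 8 (3S)-3-(iodomethyl)-2,6-dimethylhepta-1,5-diene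
Conditions: I2, PPh3, imidazole, CH2Cl2, 0 → 23 °C
Reagents that add atoms: iodine, II
Why: Appel-type iodination of a primary homoallylic alcohol, with no allylic transposition possible and the stereocentre untouched.

Step 5
Reactants: 8 (3S)-3-(iodomethyl)-2,6-dimethylhepta-1,5-diene; 9 2-bromo-1,3-dimethoxybenzene
Product: 11 1,3-dimethoxy-2-[(2R)-5-methyl-2-(prop-1-en-2-yl)hex-4-en-1-yl]benzene, via alkylzinc iodide 10 (not isolated)
Conditions: Zn dust, LiCl, THF, 40 °C; then 9, Pd(OAc)2 (2 mol %), SPhos (4 mol %), THF, 60 °C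
Reagents that add atoms: none
Why: LiCl-promoted zinc insertion into the primary iodide followed by Negishi coupling, with a biaryl dialkylphosphine ligand chosen for the doubly ortho-substituted, electron-rich aryl bromide; the stereocentre β to zinc is not involved (descriptor changes to R by priority only).

Step 6
Reactants: 11 1,3-dimethoxy-2-[(2R)-5-methyl-2-(prop-1-en-2-yl)hex-4-en-1-yl]benzene
Product: 12 1,5-dimethoxy-6-[(2R)-5-methyl-2-(prop-1-en-2-yl)hex-4-en-1-yl]cyclohexa-1,4-diene
Conditions: Li, NH3 (l), t-BuOH, THF, −78 °C; then solid NH4Cl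
Reagents that add atoms: none
Why: Birch reduction of a 2-alkyl-1,3-dimethoxybenzene places both methoxy groups on the double bonds of the 2,5-dihydro isomer, and isolated alkenes are inert to Li/NH3; the ring carbon bearing the chain lies on a mirror plane, so no stereocentre arises.

Step 7
Reactants: 12 1,5-dimethoxy-6-[(2R)-5-methyl-2-(prop-1-en-2-yl)hex-4-en-1-yl]cyclohexa-1,4-diene; 13 (2E)-1-bromo-3,7-dimethylocta-2,6-diene (geranyl bromide)
Product: 15 6-[(2E)-3,7-dimethylocta-2,6-dien-1-yl]-1,5-dimethoxy-6-[(2R)-5-methyl-2-(prop-1-en-2-yl)hex-4-en-1-yl]cyclohexa-1,4-diene, via dienyllithium 14 (not isolated)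
Conditions: t-BuLi, THF, −78 °C; then 13, −78 → −40 °C
Reagents that add atoms: none
Why: the C–H flanked by both methoxy-bearing carbons is removed selectively (lithium coordination, and a pentadienyl anion whose charge avoids the oxygenated carbons), and the anion is alkylated at its central carbon by SN2 attack on the allylic bromide, which keeps the E geometry; the new quaternary carbon lies on the mirror plane and is not a stereocentre.

Step 8
Reactants: 15 6-[(2E)-3,7-dimethylocta-2,6-dien-1-yl]-1,5-dimethoxy-6-[(2R)-5-methyl-2-(prop-1-en-2-yl)hex-4-en-1-yl]cyclohexa-1,4-diene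
Product: 16 4-[(2E)-3,7-dimethylocta-2,6-dien-1-yl]-3,5-dimethoxy-4-[(2R)-5-methyl-2-(prop-1-en-2-yl)hex-4-en-1-yl]cyclohexa-2,5-dien-1-one
Conditions: (C5H5NH)2Cr2O7 (pyridinium dichromate, promoter), t-BuOOH, Celite, benzene, 10 → 23 °C
Reagents that add atoms: tert-butyl hydroperoxide, CC(C)(C)OO
Why: bis-allylic oxidation of a Birch-type 1,4-diene to the cross-conjugated dienone with hexavalent chromium and t-BuOOH; the ring CH2 between the two enol ethers has by far the weakest C–H bond in the molecule, and the quaternary carbon blocks aromatization.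

Step 9
Reactants: 16 4-[(2E)-3,7-dimethylocta-2,6-dien-1-yl]-3,5-dimethoxy-4-[(2R)-5-methyl-2-(prop-1-en-2-yl)hex-4-en-1-yl]cyclohexa-2,5-dien-1-one
Product: 19 (1R,5S,7R)-5-[(2E)-3,7-dimethylocta-2,6-dien-1-yl]-4-methoxy-8,8-dimethyl-7-(3-methylbut-2-en-1-yl)bicyclo[3.3.1]non-3-ene-2,9-dione, via tertiary carbocation 17 (not isolated), via methyloxocarbenium ion 18 (not isolated)
Conditions: HCO2H (98%), 0.02 M, 23 °C, argon, dark
Reagents that add atoms: none
Why: Formic acid protonates the isopropenyl CH2 to the tertiary C8 cation 17, the α-carbon of one vinylogous ester unit of the dienone attacks it to give the methyloxocarbenium ion 18, and formate removes the methyl group as methyl formate to unveil the C9 ketone. The closest known reaction type is the formic-acid-mediated biomimetic cation–enol ether cyclization that forges the C1–C8 bond of bicyclic polyprenylated acylphloroglucinols from O-methylated dearomatized precursors, run here in the desymmetrizing manner known from epoxide-initiated cyclizations of 6,6-disubstituted 1,5-dimethoxycyclohexa-1,4-dienes. Ring B closes in a 6-exo-trig mode with respect to the isopropenyl group and a 6-(enolendo) mode with respect to the enol ether, through a chair transition state. C7 is carried in from 16; C5 and C1 are created together by the choice between the two diastereotopic enol ether carbons, and C7 controls that choice because only one chair places the C7 prenyl group equatorial (exo), the other forcing it syn-axial to both bonds that ring A makes with C1 and C5. The step needs site selectivity for the 1,1-disubstituted alkene over three trisubstituted alkenes and C- over O-alkylation; the first is secured by π-participation of the enol ether carbon held five atoms from C8, a far better π-nucleophile than any side-chain alkene, whose own protonation is reversible, and the second by the methyl ethers, since O-attack gives a tertiary alkyl oxonium ion that can only re-ionize.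

Step 10
Reactants: 19 (1R,5S,7R)-5-[(2E)-3,7-dimethylocta-2,6-dien-1-yl]-4-methoxy-8,8-dimethyl-7-(3-methylbut-2-en-1-yl)bicyclo[3.3.1]non-3-ene-2,9-dione; 4 1-bromo-3-methylbut-2-ene
Product: 21 (1R,5S,7R)-5-[(2E)-3,7-dimethylocta-2,6-dien-1-yl]-4-methoxy-8,8-dimethyl-1,7-bis(3-methylbut-2-en-1-yl)bicyclo[3.3.1]non-3-ene-2,9-dione, via bridgehead lithio species 20 (not isolated)
Conditions: LiN(iPr)2, THF, −78 °C; then 4, −78 → −20 °C
Reagents that add atoms: none
Why: bridgehead lithiation–alkylation of a bicyclo[3.3.1]nonane trione enol ether: C1–H, flanked by the C2 and C9 carbonyl groups, is the most acidic sp3 C–H, and the pyramidal bridgehead carbanion can only be alkylated with retention, so the quaternary C1 is fixed by the cage.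

Step 11
Reactants: 22 3,4-dihydroxybenzoic acid
Product: 23 tert-butyldimethylsilyl 3,4-bis[(tert-butyldimethylsilyl)oxy]benzoate
Conditions: TBSCl (3.5 equiv), imidazole, DMF, 23 °C
Reagents that add atoms: tert-butyldimethylsilyl chloride, CC(C)(C)[Si](C)(C)Cl
Why: exhaustive silylation of both phenols and the acid under standard imidazole/DMF conditions.

Step 12
Reactants: 23 tert-butyldimethylsilyl 3,4-bis[(tert-butyldimethylsilyl)oxy]benzoate
Product: 24 3,4-bis[(tert-butyldimethylsilyl)oxy]benzoyl chloride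
Conditions: (COCl)2, DMF (cat.), CH2Cl2, 0 → 23 °C
Reagents that add atoms: oxalyl chloride, O=C(Cl)C(Cl)=O
Why: direct conversion of a silyl ester into the acid chloride by the Vilsmeier-type reagent under neutral conditions, which leaves the aryl silyl ethers intact.

Step 13
Reactants: 21 (1R,5S,7R)-5-[(2E)-3,7-dimethylocta-2,6-dien-1-yl]-4-methoxy-8,8-dimethyl-1,7-bis(3-methylbut-2-en-1-yl)bicyclo[3.3.1]non-3-ene-2,9-dione; 24 3,4-bis[(tert-butyldimethylsilyl)oxy]benzoyl chloride
Product: 26 (1S,5S,7R)-3-{3,4-bis[(tert-butyldimethylsilyl)oxy]benzoyl}-5-[(2E)-3,7-dimethylocta-2,6-dien-1-yl]-4-methoxy-8,8-dimethyl-1,7-bis(3-methylbut-2-en-1-yl)bicyclo[3.3.1]non-3-ene-2,9-dione, via C3-lithio species 25 (not isolated)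
Conditions: lithium 2,2,6,6-tetramethylpiperidide, THF, −78 °C; then 24, −78 → −40 °C
Reagents that add atoms: none
Why: directed vinyl lithiation at C3, between the C2 carbonyl and the C4 methoxy group, followed by acylation with the acid chloride, as established for enol ethers of bicyclo[3.3.1]nonane-2,4,9-triones; no stereocentre is formed (the C1 descriptor changes by priority only).

Step 14
Reactants: 26 (1S,5S,7R)-3-{3,4-bis[(tert-butyldimethylsilyl)oxy]benzoyl}-5-[(2E)-3,7-dimethylocta-2,6-dien-1-yl]-4-methoxy-8,8-dimethyl-1,7-bis(3-methylbut-2-en-1-yl)bicyclo[3.3.1]non-3-ene-2,9-dione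
Product: 27 (1S,5S,7R)-3-(3,4-dihydroxybenzoyl)-5-[(2E)-3,7-dimethylocta-2,6-dien-1-yl]-4-methoxy-8,8-dimethyl-1,7-bis(3-methylbut-2-en-1-yl)bicyclo[3.3.1]non-3-ene-2,9-dione
Conditions: Et3N·3HF, THF, 23 °C; aq NaHCO3 work-up
Reagents that add atoms: none
Why: buffered fluoride cleavage of aryl silyl ethers, mild enough for the vinylogous ester and the acid-sensitive prenyl and geranyl groups.

Step 15
Reactants: 27 (1S,5S,7R)-3-(3,4-dihydroxybenzoyl)-5-[(2E)-3,7-dimethylocta-2,6-dien-1-yl]-4-methoxy-8,8-dimethyl-1,7-bis(3-methylbut-2-en-1-yl)bicyclo[3.3.1]non-3-ene-2,9-dione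
Product: 28 (1S,5S,7R)-3-(3,4-dihydroxybenzoyl)-5-[(2E)-3,7-dimethylocta-2,6-dien-1-yl]-4-hydroxy-8,8-dimethyl-1,7-bis(3-methylbut-2-en-1-yl)bicyclo[3.3.1]non-3-ene-2,9-dione (CNP0160101.3)
Conditions: LiCl, DMSO, 120 °C, argon; then aq citric acid
Reagents that add atoms: none
Why: Krapcho-type SN2 demethylation of the vinylogous methyl ester by chloride under neutral conditions, which should release the enolized triketone as its lithium salt and so protect it from acid-induced cyclization onto the prenyl groups.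

**Compound list**

1 | (4S)-4-benzyl-1,3-oxazolidin-2-one | O=C1OC[C@H](Cc2ccccc2)N1 | starting material
2 | 3-methylbut-2-enoyl chloride | CC(C)=CC(Cl)=O | starting material
3 | (4S)-4-benzyl-3-(3-methylbut-2-enoyl)-1,3-oxazolidin-2-one | O=C1OC[C@H](Cc2ccccc2)N1C(=O)C=C(C)C | intermediate
4 | 1-bromo-3-methylbut-2-ene | CC(C)=CCBr | starting material
5 | sodium (Z)-dienolate of 3 | O=C1OC[C@H](Cc2ccccc2)N1/C([O-])=C/C(C)=C.[Na+] | intermediate
6 | (4S)-4-benzyl-3-[(2S)-5-methyl-2-(prop-1-en-2-yl)hex-4-enoyl]-1,3-oxazolidin-2-one | O=C1OC[C@H](Cc2ccccc2)N1C(=O)[C@@H](CC=C(C)C)C(C)=C | intermediate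
7 | (2S)-5-methyl-2-(prop-1-en-2-yl)hex-4-en-1-ol | OC[C@@H](CC=C(C)C)C(C)=C | intermediate
8 | (3S)-3-(iodomethyl)-2,6-dimethylhepta-1,5-diene | IC[C@@H](CC=C(C)C)C(C)=C | intermediate
9 | 2-bromo-1,3-dimethoxybenzene | COc1cccc(OC)c1Br | starting material
10 | [(2S)-5-methyl-2-(prop-1-en-2-yl)hex-4-en-1-yl]zinc iodide | I[Zn]C[C@@H](CC=C(C)C)C(C)=C | intermediate
11 | 1,3-dimethoxy-2-[(2R)-5-methyl-2-(prop-1-en-2-yl)hex-4-en-1-yl]benzene | COc1cccc(OC)c1C[C@@H](CC=C(C)C)C(C)=C | intermediate
12 | 1,5-dimethoxy-6-[(2R)-5-methyl-2-(prop-1-en-2-yl)hex-4-en-1-yl]cyclohexa-1,4-diene | COC1=CCC=C(OC)C1C[C@@H](CC=C(C)C)C(C)=C | intermediate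
13 | (2E)-1-bromo-3,7-dimethylocta-2,6-diene | BrC/C=C(\C)CCC=C(C)C | starting material
14 | 6-lithio derivative of 12 (2,6-dimethoxy-1-alkylcyclohexa-2,5-dien-1-yllithium) | [Li]C1(C[C@@H](CC=C(C)C)C(C)=C)C(OC)=CCC=C1OC | intermediate
15 | 6-[(2E)-3,7-dimethylocta-2,6-dien-1-yl]-1,5-dimethoxy-6-[(2R)-5-methyl-2-(prop-1-en-2-yl)hex-4-en-1-yl]cyclohexa-1,4-diene | COC1=CCC=C(OC)C1(C/C=C(\C)CCC=C(C)C)C[C@@H](CC=C(C)C)C(C)=C | intermediate
16 | 4-[(2E)-3,7-dimethylocta-2,6-dien-1-yl]-3,5-dimethoxy-4-[(2R)-5-methyl-2-(prop-1-en-2-yl)hex-4-en-1-yl]cyclohexa-2,5-dien-1-one | COC1=CC(=O)C=C(OC)C1(C/C=C(\C)CCC=C(C)C)C[C@@H](CC=C(C)C)C(C)=C | intermediate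
17 | tertiary C8 carbocation from 16 (formate salt) | COC1=CC(=O)C=C(OC)C1(C/C=C(\C)CCC=C(C)C)C[C@@H](CC=C(C)C)[C+](C)C.[O-]C=O | intermediate
18 | C9 O-methyloxocarbenium ion of 19 (formate salt) | CC(C)=CCC/C(C)=C/C[C@]12C[C@@H](CC=C(C)C)C(C)(C)[C@H](C(=O)C=C1OC)C2=[O+]C.[O-]C=O | intermediate
19 | (1R,5S,7R)-5-[(2E)-3,7-dimethylocta-2,6-dien-1-yl]-4-methoxy-8,8-dimethyl-7-(3-methylbut-2-en-1-yl)bicyclo[3.3.1]non-3-ene-2,9-dione | CC(C)=CCC/C(C)=C/C[C@]12C[C@@H](CC=C(C)C)C(C)(C)[C@H](C(=O)C=C1OC)C2=O | intermediate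
20 | 1-lithio derivative of 19 | CC(C)=CCC/C(C)=C/C[C@]12C[C@@H](CC=C(C)C)C(C)(C)[C@]([Li])(C(=O)C=C1OC)C2=O | intermediate
21 | (1R,5S,7R)-5-[(2E)-3,7-dimethylocta-2,6-dien-1-yl]-4-methoxy-8,8-dimethyl-1,7-bis(3-methylbut-2-en-1-yl)bicyclo[3.3.1]non-3-ene-2,9-dione | CC(C)=CCC/C(C)=C/C[C@]12C[C@@H](CC=C(C)C)C(C)(C)[C@](CC=C(C)C)(C(=O)C=C1OC)C2=O | intermediate
22 | 3,4-dihydroxybenzoic acid | OC(=O)c1ccc(O)c(O)c1 | starting material
23 | tert-butyldimethylsilyl 3,4-bis[(tert-butyldimethylsilyl)oxy]benzoate | CC(C)(C)[Si](C)(C)OC(=O)c1ccc(O[Si](C)(C)C(C)(C)C)c(O[Si](C)(C)C(C)(C)C)c1 | intermediate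
24 | 3,4-bis[(tert-butyldimethylsilyl)oxy]benzoyl chloride | ClC(=O)c1ccc(O[Si](C)(C)C(C)(C)C)c(O[Si](C)(C)C(C)(C)C)c1 | intermediate
25 | 3-lithio derivative of 21 | CC(C)=CCC/C(C)=C/C[C@]12C[C@@H](CC=C(C)C)C(C)(C)[C@](CC=C(C)C)(C(=O)C([Li])=C1OC)C2=O | intermediate
26 | (1S,5S,7R)-3-{3,4-bis[(tert-butyldimethylsilyl)oxy]benzoyl}-5-[(2E)-3,7-dimethylocta-2,6-dien-1-yl]-4-methoxy-8,8-dimethyl-1,7-bis(3-methylbut-2-en-1-yl)bicyclo[3.3.1]non-3-ene-2,9-dione | CC(C)=CCC/C(C)=C/C[C@]12C[C@@H](CC=C(C)C)C(C)(C)[C@](CC=C(C)C)(C(=O)C(C(=O)c3ccc(O[Si](C)(C)C(C)(C)C)c(O[Si](C)(C)C(C)(C)C)c3)=C1OC)C2=O | intermediate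
27 | (1S,5S,7R)-3-(3,4-dihydroxybenzoyl)-5-[(2E)-3,7-dimethylocta-2,6-dien-1-yl]-4-methoxy-8,8-dimethyl-1,7-bis(3-methylbut-2-en-1-yl)bicyclo[3.3.1]non-3-ene-2,9-dione | CC(C)=CCC/C(C)=C/C[C@]12C[C@@H](CC=C(C)C)C(C)(C)[C@](CC=C(C)C)(C(=O)C(C(=O)c3ccc(O)c(O)c3)=C1OC)C2=O | intermediate
28 | (1S,5S,7R)-3-(3,4-dihydroxybenzoyl)-5-[(2E)-3,7-dimethylocta-2,6-dien-1-yl]-4-hydroxy-8,8-dimethyl-1,7-bis(3-methylbut-2-en-1-yl)bicyclo[3.3.1]non-3-ene-2,9-dione | CC(C)=CCC/C(C)=C/C[C@]12C[C@@H](CC=C(C)C)C(C)(C)[C@](CC=C(C)C)(C(=O)C(C(=O)c3ccc(O)c(O)c3)=C1O)C2=O | target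

**Step count and risks**

Total step count: 15. Longest linear sequence: 13 steps (steps 1–10 and 13–15).

Steps most likely to fail:

Step 9. What may go wrong: non-selective protonation, in which the trisubstituted alkenes of the geranyl and prenyl groups compete with the isopropenyl group and lead to cation–olefin cyclization of the geranyl chain or to formate addition, together with loss of nucleophilicity by O-protonation of the dienone. The fallback sets out from 16 and avoids Brønsted acid. Hydrogen-atom-transfer Markovnikov hydrochlorination (Co(BF4)2·6H2O with a salen-type ligand, TsCl, PhSiH3, EtOH, 23 °C) is selective for the 1,1-disubstituted alkene and should give 4-[(2R)-2-(2-chloropropan-2-yl)-5-methylhex-4-en-1-yl]-4-[(2E)-3,7-dimethylocta-2,6-dien-1-yl]-3,5-dimethoxycyclohexa-2,5-dien-1-one F1. Solvolysis of F1 in (CF3)2CHOH buffered with 2,6-lutidine ionizes only the tertiary C–Cl bond; the C8 cation should cyclize through the same chair, and the released chloride demethylates the oxocarbenium ion, so the sequence comes back at 19.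

Step 10. What may go wrong: metalation at C3 instead of C1, or proton return because C–C bond formation at the bridgehead carbanion beside the quaternary C8 is slow. The fallback sets out from 19 and replaces the polar alkylation by a radical one, which is insensitive to the neighbouring quaternary centre. Trapping of the bridgehead anion with the small electrophile iodine (LiN(iPr)2, THF, −78 °C; then I2) should give (1S,5S,7R)-5-[(2E)-3,7-dimethylocta-2,6-dien-1-yl]-1-iodo-4-methoxy-8,8-dimethyl-7-(3-methylbut-2-en-1-yl)bicyclo[3.3.1]non-3-ene-2,9-dione F2. Keck allylation of F2 (allyltributylstannane, AIBN, benzene, 80 °C) should give (1R,5S,7R)-5-[(2E)-3,7-dimethylocta-2,6-dien-1-yl]-4-methoxy-8,8-dimethyl-7-(3-methylbut-2-en-1-yl)-1-(prop-2-en-1-yl)bicyclo[3.3.1]non-3-ene-2,9-dione F3. Cross-metathesis of F3 with 2-methyl-2-butene (second-generation Hoveyda–Grubbs catalyst, 23 °C, short reaction time) then converts the monosubstituted allyl group into prenyl and comes back at 21; the prenyl-type termini exchange degenerately, and the internal trisubstituted alkene of the geranyl chain should react much more slowly but is the weak point of this fallback.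

Step 8. What may go wrong: over-oxidation, that is epoxidation or allylic oxidation of the side-chain alkenes and oxidative degradation of the enol ethers, instead of selective ketonization of the ring CH2. The fallback sets out from 9 and the alkylzinc iodide 10 and brings the oxygen in at the arene stage, so that ring A is made by alkylative dearomatization of a phenol instead of by Birch reduction and oxidation.
- Iridium-catalysed C–H borylation of 9 at the only unhindered position ([Ir(OMe)(cod)]2, 4,4'-di-tert-butyl-2,2'-bipyridine, B2pin2, THF, 80 °C) should give 2-(4-bromo-3,5-dimethoxyphenyl)-4,4,5,5-tetramethyl-1,3,2-dioxaborolane F4, which is oxidized in the same flask (NaBO3·4H2O, THF/H2O) to 4-bromo-3,5-dimethoxyphenol F5.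
- Silylation (TBSCl, imidazole, DMF) gives (4-bromo-3,5-dimethoxyphenoxy)(tert-butyl)dimethylsilane F6.
- Negishi coupling of F6 with 10 (Pd(OAc)2, SPhos, THF, 60 °C) gives tert-butyl{3,5-dimethoxy-4-[(2R)-5-methyl-2-(prop-1-en-2-yl)hex-4-en-1-yl]phenoxy}dimethylsilane F7, and Bu4NF (THF, 0 °C) releases 3,5-dimethoxy-4-[(2R)-5-methyl-2-(prop-1-en-2-yl)hex-4-en-1-yl]phenol F8.
- Para-selective dearomative allylation of F8 with geraniol through a π-allyl complex of zerovalent palladium (Pd(OAc)2, PPh3, Ti(OiPr)4, benzene, 50 °C), a reaction type established for 4-substituted 3,5-dimethoxyphenols, should then give the dienone and come back at 16.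

Further compounds
F1 | step 9 | 4-[(2R)-2-(2-chloropropan-2-yl)-5-methylhex-4-en-1-yl]-4-[(2E)-3,7-dimethylocta-2,6-dien-1-yl]-3,5-dimethoxycyclohexa-2,5-dien-1-one | COC1=CC(=O)C=C(OC)C1(C/C=C(\C)CCC=C(C)C)C[C@@H](CC=C(C)C)C(C)(C)Cl
F2 | step 10 | (1S,5S,7R)-5-[(2E)-3,7-dimethylocta-2,6-dien-1-yl]-1-iodo-4-methoxy-8,8-dimethyl-7-(3-methylbut-2-en-1-yl)bicyclo[3.3.1]non-3-ene-2,9-dione | CC(C)=CCC/C(C)=C/C[C@]12C[C@@H](CC=C(C)C)C(C)(C)[C@](I)(C(=O)C=C1OC)C2=O
F3 | step 10 | (1R,5S,7R)-5-[(2E)-3,7-dimethylocta-2,6-dien-1-yl]-4-methoxy-8,8-dimethyl-7-(3-methylbut-2-en-1-yl)-1-(prop-2-en-1-yl)bicyclo[3.3.1]non-3-ene-2,9-dione | CC(C)=CCC/C(C)=C/C[C@]12C[C@@H](CC=C(C)C)C(C)(C)[C@](CC=C)(C(=O)C=C1OC)C2=O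
F4 | step 8 | 2-(4-bromo-3,5-dimethoxyphenyl)-4,4,5,5-tetramethyl-1,3,2-dioxaborolane | COc1cc(B2OC(C)(C)C(C)(C)O2)cc(OC)c1Br
F5 | step 8 | 4-bromo-3,5-dimethoxyphenol | COc1cc(O)cc(OC)c1Br
F6 | step 8 | (4-bromo-3,5-dimethoxyphenoxy)(tert-butyl)dimethylsilane | COc1cc(O[Si](C)(C)C(C)(C)C)cc(OC)c1Br
F7 | step 8 | tert-butyl{3,5-dimethoxy-4-[(2R)-5-methyl-2-(prop-1-en-2-yl)hex-4-en-1-yl]phenoxy}dimethylsilane | COc1cc(O[Si](C)(C)C(C)(C)C)cc(OC)c1C[C@@H](CC=C(C)C)C(C)=C
F8 | step 8 | 3,5-dimethoxy-4-[(2R)-5-methyl-2-(prop-1-en-2-yl)hex-4-en-1-yl]phenol | COc1cc(O)cc(OC)c1C[C@@H](CC=C(C)C)C(C)=C
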